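The alpha run, charged at 0.22 M, ended with less single ring than the beta run at 0.14 M, 47.0 % against 56.3 %, so I took ring closure to be first order in substrate and competing with second-order dimerisation.

| flask | substrate | remark | time |
|---|---|---|---|
| beta | 0.14 M | run made earlier |  |
| alpha | 0.22 M | run made earlier |  |
| flask | 0.10 M |  | 30 min |

| run | time / min | open dimer / % | single ring / % |
|---|---|---|---|
| beta | 0.250 | 23.1 | 22.6 |
| beta | 1.00 | 16.3 | 45.0 |
| beta | 5.00 | 0.8 | 56.7 |
| beta | 25.0 | 0 | 56.3 |
| alpha | 0.250 | 28.3 | 20.7 |
| alpha | 1.00 | 17.9 | 36.9 |
| alpha | 5.00 | 0.8 | 46.6 |
| alpha | 25.0 | 0 | 47.0 |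

(scatter of a reading: 0.3 percentage points)

- time up to 30 min at which open dimer stands highest
- the amount of open dimer, in percent of the substrate charged, at that time

- percent here means substrate units held: one open dimer counts as two
- the analysis behind the earlier runs scatters by 0.3 percentage points, standard deviation
- a reading or a percentage of single ring counts all its forms, free or not

How much single ring would the flask give? I let x be the substrate used by dimerisation over that used by ring closure at the start. Integrating the substrate's rate law then gives a ring yield of ln(1+x)/x. The beta plateau, 56.5 %, solves to x = 1.87, so the competition number g, x per unit of charged [substrate], a selectivity factor, is 13.4 M⁻¹. For the alpha run g gives 46.6 %, and the plateau read there is 46.8 %. For the flask x is 1.34 and the ring yield 63.5 %.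

How much of what does not end as single ring stands as open dimer early in a run? The readings at 0.250 min show 0.531 of it in the beta run and 0.532 in the alpha run. I assumed that the beta share, read at that one time, would hold at the peak of the flask, so I expected about 19.4 % of open dimer there, and I reckoned no time for it.

The forecast gave 19.3 % at 0.33 min, “well before the ring builds up enough to matter”.

The flask peaked at 20.1 % at 0.377 min and ended with 63.9 % of single ring.

    substrate → single ring (k = 0.0250 s⁻¹)
    2 substrate → open dimer (k = 0.170 M⁻¹ s⁻¹)
    substrate + open dimer → open trimer (k = 0.150 M⁻¹ s⁻¹)
    open dimer → ring dimer (k = 0.0130 s⁻¹)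
    substrate + single ring ⇌ idle adduct, settled at all times (K = 8.30 M⁻¹)

I took the same reckoning to the neighbouring flask charged at 0.40 M, with the time held. There x is 5.35, which gave a ring yield of 34.6 % and, with the beta share, a peak of 34.7 % open dimer. That flask ended with 33.8 % of single ring, all forms counted, and 38.2 % of ring dimer. Its open dimer peaked at 34.3 %.

All runs are simulated on assumed constants; noise was put on by code.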